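**Plan**

- The target is epicatechin-(4β→8)-epicatechin 3-O-gallate-(4β→8)-epicatechin 3-O-gallate. Retrosynthetically, eighteen O-benzyl groups are removed, then the C2–aryl and C3–O bonds of the top unit are cut (aryl transfer to a 2,3-epoxychroman), then C4–C4a and O1–C2 of the top ring C (phenol plus enal). The C8–vinyl bond of the middle unit, the middle C4–bottom C8 bond and the two gallate esters follow.
- The annulation is possible because the top ring C is fused to a phloroglucinol-type ring A through C4a and C8a–O1, this ring A has only H at C6 and C8, and C4 carries nothing but C8 of the middle unit. C4a and O1 therefore come from a symmetrical 3,5-dioxygenated phenol and C4–C3–C2 from a β-aryl enal.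
- Forward: the middle and bottom flavans come intact from (−)-epicatechin and are joined by a cationic 4→8 coupling. An enal is placed on middle C8, the top ring C is closed as a lactol, dehydrated and epoxidised, and the top ring B is attached last, before global debenzylation.
- Stereochemistry: C2 and C3 of the middle and bottom units come from the chiral pool. Middle C4 is set by attack trans to the 3-O-gallate, top C4 by the aminocatalyst, top C3 by epoxidation anti to the C4 substituent, and top C2 by syn delivery of the aryl group from aluminium.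

Key step: step 8

Remark on the chemistry: flavan numbering is used. "Top" is the unit with the free 3-OH; "middle" and "bottom" are the two 3-O-gallates. α is the face of a ring C that carries the 2-aryl group and the 3-oxygen of epicatechin, β the opposite face. ECG(Bn7) stands for 5,7,3',4'-tetra-O-benzylepicatechin 3-O-[3,4,5-tris(benzyloxy)benzoate]. Compounds 3, 9, 12 and 16 are assumed to be purchasable.

**Step 1**
Reactants: 1 (−)-epicatechin
Product: 2 5,7,3',4'-tetra-O-benzyl-(−)-epicatechin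
Conditions: BnBr (4.4 equiv), K2CO3, DMF, −10 °C to rt, argon
Reagents that add atoms: benzyl bromide, BrCc1ccccc1
Why: Williamson etherification with carbonate alkylates only the four phenols and leaves the secondary 3-OH free, and the cold, oxygen-free medium avoids C2 epimerisation, so the 2R,3R centres are taken over from the chiral pool.

**Step 2**
Reactants: 2 5,7,3',4'-tetra-O-benzyl-(−)-epicatechin; 3 3,4,5-tris(benzyloxy)benzoic acid
Product: 4 ECG(Bn7), the bottom unit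
Conditions: DCC, DMAP (cat.), CH2Cl2, 0 °C to rt
Reagents that add atoms: none
Why: Steglich esterification acylates the hindered axial 3-OH through the acylpyridinium ion without touching a stereocentre.

**Step 3**
Reactants: 2 5,7,3',4'-tetra-O-benzyl-(−)-epicatechin
Product: 5 8-bromo-5,7,3',4'-tetra-O-benzyl-(−)-epicatechin
Conditions: NBS (1.0 equiv), CH2Cl2, −78 °C to rt
Reagents that add atoms: N-bromosuccinimide, O=C1CCC(=O)N1Br
Why: Electrophilic aromatic bromination of the phloroglucinol-type ring A goes to C8, its most nucleophilic position, and the bromine later blocks C8 against self-condensation and serves as the cross-coupling handle.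

**Step 4**
Reactants: 5 8-bromo-5,7,3',4'-tetra-O-benzyl-(−)-epicatechin
Product: 6 8-bromo-4β-(2-ethoxyethoxy)-5,7,3',4'-tetra-O-benzylepicatechin (C4–O trans to 3-OH)
Conditions: DDQ (2 equiv), 2-ethoxyethanol (5 equiv), CH2Cl2, rt
Reagents that add atoms: 2-ethoxyethanol, CCOCCO
Why: DDQ abstracts hydride from the benzylic C4 (oxidative benzylic etherification) and the alcohol traps the ring-A-stabilised cation from the β face, anti to the 3-OH and the 2-aryl group.

**Step 5**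
Reactants: 6 8-bromo-4β-(2-ethoxyethoxy)-5,7,3',4'-tetra-O-benzylepicatechin; 3 3,4,5-tris(benzyloxy)benzoic acid
Product: 7 8-bromo-4β-(2-ethoxyethoxy)-ECG(Bn7), the middle-unit electrophile
Conditions: DCC, DMAP, CH2Cl2, rt
Reagents that add atoms: none
Why: Steglich esterification as in step 2, with the C4 ether inert to the neutral acylation conditions.

**Step 6**
Reactants: 7 8-bromo-4β-(2-ethoxyethoxy)-ECG(Bn7); 4 ECG(Bn7)
Product: 8 8-bromo-ECG(Bn7)-(4β→8)-ECG(Bn7), the bromo dimer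
Conditions: TMSOTf (0.2 equiv), CH2Cl2, −40 °C, twofold excess of the nucleophile; Et3N quench
Reagents that add atoms: none
Why: Lewis-acid ionisation of the C4 ether gives a benzylic cation, shielded on the α face by the neighbouring gallate, which undergoes Friedel–Crafts attack by C8 of 4 from the β face and so sets middle C4 trans to the 3-O-gallate, while the bromine keeps 7 from condensing with itself.

**Step 7**
Reactants: 8 bromo dimer; 9 (E)-2-(3,3-diethoxyprop-1-enyl)-4,4,5,5-tetramethyl-1,3,2-dioxaborolane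
Product: 11 8-[(E)-3-oxoprop-1-enyl]-ECG(Bn7)-(4β→8)-ECG(Bn7) (dimer enal), via dimer diethyl acetal 10 (not isolated)
Conditions: Pd(OAc)2 (10 mol %), SPhos (20 mol %), K3PO4, toluene/H2O, 80 °C; then PPTS, acetone/H2O, rt
Reagents that add atoms: water, O
Why: Suzuki–Miyaura coupling, in which the bulky biarylphosphine lets zerovalent palladium insert into the hindered, electron-rich C8–Br bond and the alkenyl group is transferred with retention of the E geometry, is followed by mild hydrolysis of the allylic acetal, which the esters and benzyl ethers tolerate.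

**Step 8**
Reactants: 11 dimer enal; 12 3,5-bis(benzyloxy)phenol
Product: 13 top-unit lactol: 5,7-bis(benzyloxy)chroman-2-ol carrying C8 of ECG(Bn7)-(4β→8)-ECG(Bn7) at C4 (β) as an anomeric mixture
Conditions: (S)-α,α-diphenylprolinol trimethylsilyl ether (20 mol %), PhCO2H (20 mol %), CH2Cl2, 0 °C to rt, twofold excess of the phenol
Reagents that add atoms: none
Why: The pyrrolidine and enal 11 give an (E), s-trans iminium ion (benzoic acid speeds its formation and turnover), an ortho carbon of phenol 12 adds to the β-carbon in a Friedel–Crafts conjugate addition, the enamine is protonated and hydrolysed, and the phenolic oxygen then adds to the freed aldehyde, so the two partners combine one to one with nothing split off. The closest known reaction type is the diarylprolinol-silyl-ether-catalysed Friedel–Crafts alkylation/hemiacetalisation of naphthols and alkoxyphenols with enals to 4-substituted chroman-2-ols. The top ring C closes by 6-exo-trig addition of the phenol oxygen to the aldehyde carbon (C4–C4a first, then O1–C2), and the anomeric mixture is of no consequence because C2 becomes trigonal again in step 9. The new C4 stereocentre is under catalyst control: the diphenyl(silyloxy)methyl group of the (S)-catalyst covers one face of the iminium β-carbon, so the arene should add to the open face, placing the middle-unit aryl group β and H-4 α as in the target, with the remote flavan stereocentres acting only as a secondary influence. The step needs C- over O-alkylation and ortho over para attack, which hydrogen bonding of the free OH and the draining of the ortho adduct as the lactol provide; the two ortho carbons of 12 are equivalent, so one constitution results, and the excess of phenol suppresses a second alkylation.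

**Step 9**
Reactants: 13 top-unit lactol
Product: 15 5,7-bis(benzyloxy)-4H-chromene bearing the same C4 (β) dimer substituent, via anomeric mesylate 14 (not isolated)
Conditions: MsCl (2 equiv), Et3N (5 equiv), CH2Cl2, 0 °C to rt
Reagents that add atoms: none
Why: Sulfonylation of the anomeric hydroxyl and base-assisted loss of mesylate through the aryloxy-stabilised oxocarbenium ion, with removal of a C3 proton (lactol dehydration to a cyclic enol ether), gives the C2=C3 double bond and leaves C4 untouched.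

**Step 10**
Reactants: 15 top-unit 4H-chromene; 16 4-bromo-1,2-bis(benzyloxy)benzene
Product: 19 5,7,3',4'-tetra-O-benzylepicatechin-(4β→8)-ECG(Bn7)-(4β→8)-ECG(Bn7), via 2α,3α-epoxide 17 (not isolated), via triarylalane 18 (not isolated)
Conditions: DMDO (1.3 equiv), acetone/CH2Cl2, −78 to 0 °C, evaporate cold; separately the aryl bromide (9 equiv), n-BuLi, THF, −78 °C, then AlCl3 (3 equiv), −78 to 0 °C; add the crude epoxide in CH2Cl2, −78 to 0 °C; aq. NaHCO3
Reagents that add atoms: dimethyldioxirane, CC1(C)OO1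
Why: Proposed new method: DMDO should epoxidise the electron-rich enol ether on the α face, anti to the large 4β substituent (the known epoxidation of glycals and enol ethers), and the crude epoxide is expected to open at C2 with retention, because aluminium binds the epoxide oxygen, ionises the C2–O bond to an aryloxy-stabilised oxocarbenium/aluminate pair and passes an aryl group to the same α face, setting C2 (aryl α) cis to the new C3 oxygen (α); the closest known reaction type is the syn opening of 1,2-anhydro sugars by triarylalanes to 1,2-cis C-aryl glycosides, which has not been shown on 2,3-epoxychromans.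

**Step 11**
Reactants: 19 octadeca-O-benzyl trimer
Product: 20 epicatechin-(4β→8)-epicatechin 3-O-gallate-(4β→8)-epicatechin 3-O-gallate
Conditions: H2 (1 atm), Pd(OH)2/C, THF/MeOH/H2O, rt
Reagents that add atoms: none
Why: Catalytic hydrogenolysis should cleave the eighteen benzyl aryl ethers under neutral conditions, while the gallate esters, the hindered C2–O1 bonds and the interflavan bonds are retained and no stereocentre is affected.

**Compound list**

1 | (−)-epicatechin, (2R,3R) | O[C@@H]1Cc2c(O)cc(O)cc2O[C@@H]1c1ccc(O)c(O)c1 | starting material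
2 | 5,7,3',4'-tetra-O-benzyl-(−)-epicatechin | O[C@@H]1Cc2c(OCc3ccccc3)cc(OCc3ccccc3)cc2O[C@@H]1c1ccc(OCc2ccccc2)c(OCc2ccccc2)c1 | intermediate
3 | 3,4,5-tris(benzyloxy)benzoic acid | O=C(O)c1cc(OCc2ccccc2)c(OCc2ccccc2)c(OCc2ccccc2)c1 | starting material
4 | ECG(Bn7): 5,7,3',4'-tetra-O-benzylepicatechin 3-O-[3,4,5-tris(benzyloxy)benzoate] | O=C(O[C@@H]1Cc2c(OCc3ccccc3)cc(OCc3ccccc3)cc2O[C@@H]1c1ccc(OCc2ccccc2)c(OCc2ccccc2)c1)c1cc(OCc2ccccc2)c(OCc2ccccc2)c(OCc2ccccc2)c1 | intermediate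
5 | 8-bromo-5,7,3',4'-tetra-O-benzyl-(−)-epicatechin | O[C@@H]1Cc2c(OCc3ccccc3)cc(OCc3ccccc3)c(Br)c2O[C@@H]1c1ccc(OCc2ccccc2)c(OCc2ccccc2)c1 | intermediate
6 | 8-bromo-4β-(2-ethoxyethoxy)-5,7,3',4'-tetra-O-benzylepicatechin (2,3-cis, 3,4-trans) | O[C@@H]1[C@@H](OCCOCC)c2c(OCc3ccccc3)cc(OCc3ccccc3)c(Br)c2O[C@@H]1c1ccc(OCc2ccccc2)c(OCc2ccccc2)c1 | intermediate
7 | 8-bromo-4β-(2-ethoxyethoxy)-ECG(Bn7) | O=C(O[C@@H]1[C@@H](OCCOCC)c2c(OCc3ccccc3)cc(OCc3ccccc3)c(Br)c2O[C@@H]1c1ccc(OCc2ccccc2)c(OCc2ccccc2)c1)c1cc(OCc2ccccc2)c(OCc2ccccc2)c(OCc2ccccc2)c1 | intermediate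
8 | 8-bromo-ECG(Bn7)-(4β→8)-ECG(Bn7), bromine on the upper unit | O=C(O[C@@H]1[C@@H](c2c(OCc3ccccc3)cc(OCc3ccccc3)c3c2O[C@H](c2ccc(OCc4ccccc4)c(OCc4ccccc4)c2)[C@H](OC(=O)c2cc(OCc4ccccc4)c(OCc4ccccc4)c(OCc4ccccc4)c2)C3)c2c(OCc3ccccc3)cc(OCc3ccccc3)c(Br)c2O[C@@H]1c1ccc(OCc2ccccc2)c(OCc2ccccc2)c1)c1cc(OCc2ccccc2)c(OCc2ccccc2)c(OCc2ccccc2)c1 | intermediate
9 | (E)-2-(3,3-diethoxyprop-1-enyl)-4,4,5,5-tetramethyl-1,3,2-dioxaborolane | CCOC(OCC)/C=C/B1OC(C)(C)C(C)(C)O1 | starting material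
10 | 8-[(E)-3,3-diethoxyprop-1-enyl]-ECG(Bn7)-(4β→8)-ECG(Bn7) | O=C(O[C@@H]1[C@@H](c2c(OCc3ccccc3)cc(OCc3ccccc3)c3c2O[C@H](c2ccc(OCc4ccccc4)c(OCc4ccccc4)c2)[C@H](OC(=O)c2cc(OCc4ccccc4)c(OCc4ccccc4)c(OCc4ccccc4)c2)C3)c2c(OCc3ccccc3)cc(OCc3ccccc3)c(/C=C/C(OCC)OCC)c2O[C@@H]1c1ccc(OCc2ccccc2)c(OCc2ccccc2)c1)c1cc(OCc2ccccc2)c(OCc2ccccc2)c(OCc2ccccc2)c1 | intermediate (not isolated)
11 | 8-[(E)-3-oxoprop-1-enyl]-ECG(Bn7)-(4β→8)-ECG(Bn7), the dimer enal | O=C(O[C@@H]1[C@@H](c2c(OCc3ccccc3)cc(OCc3ccccc3)c3c2O[C@H](c2ccc(OCc4ccccc4)c(OCc4ccccc4)c2)[C@H](OC(=O)c2cc(OCc4ccccc4)c(OCc4ccccc4)c(OCc4ccccc4)c2)C3)c2c(OCc3ccccc3)cc(OCc3ccccc3)c(/C=C/C=O)c2O[C@@H]1c1ccc(OCc2ccccc2)c(OCc2ccccc2)c1)c1cc(OCc2ccccc2)c(OCc2ccccc2)c(OCc2ccccc2)c1 | intermediate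
12 | 3,5-bis(benzyloxy)phenol | Oc1cc(OCc2ccccc2)cc(OCc2ccccc2)c1 | starting material
13 | 5,7-bis(benzyloxy)chroman-2-ol with C8 of ECG(Bn7)-(4β→8)-ECG(Bn7) at C4 (β; H-4 α), anomeric mixture | O=C(O[C@@H]1[C@@H](c2c(OCc3ccccc3)cc(OCc3ccccc3)c3c2O[C@H](c2ccc(OCc4ccccc4)c(OCc4ccccc4)c2)[C@H](OC(=O)c2cc(OCc4ccccc4)c(OCc4ccccc4)c(OCc4ccccc4)c2)C3)c2c(OCc3ccccc3)cc(OCc3ccccc3)c([C@H]3c4c(OCc5ccccc5)cc(OCc5ccccc5)cc4OC(O)C3)c2O[C@@H]1c1ccc(OCc2ccccc2)c(OCc2ccccc2)c1)c1cc(OCc2ccccc2)c(OCc2ccccc2)c(OCc2ccccc2)c1 | intermediate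
14 | 2-O-methanesulfonate of lactol 13 | O=C(O[C@@H]1[C@@H](c2c(OCc3ccccc3)cc(OCc3ccccc3)c3c2O[C@H](c2ccc(OCc4ccccc4)c(OCc4ccccc4)c2)[C@H](OC(=O)c2cc(OCc4ccccc4)c(OCc4ccccc4)c(OCc4ccccc4)c2)C3)c2c(OCc3ccccc3)cc(OCc3ccccc3)c([C@H]3c4c(OCc5ccccc5)cc(OCc5ccccc5)cc4OC(OS(C)(=O)=O)C3)c2O[C@@H]1c1ccc(OCc2ccccc2)c(OCc2ccccc2)c1)c1cc(OCc2ccccc2)c(OCc2ccccc2)c(OCc2ccccc2)c1 | intermediate (not isolated)
15 | 5,7-bis(benzyloxy)-4H-chromene with the same 4β dimer substituent | O=C(O[C@@H]1[C@@H](c2c(OCc3ccccc3)cc(OCc3ccccc3)c3c2O[C@H](c2ccc(OCc4ccccc4)c(OCc4ccccc4)c2)[C@H](OC(=O)c2cc(OCc4ccccc4)c(OCc4ccccc4)c(OCc4ccccc4)c2)C3)c2c(OCc3ccccc3)cc(OCc3ccccc3)c([C@H]3c4c(OCc5ccccc5)cc(OCc5ccccc5)cc4OC=C3)c2O[C@@H]1c1ccc(OCc2ccccc2)c(OCc2ccccc2)c1)c1cc(OCc2ccccc2)c(OCc2ccccc2)c(OCc2ccccc2)c1 | intermediate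
16 | 4-bromo-1,2-bis(benzyloxy)benzene | Brc1ccc(OCc2ccccc2)c(OCc2ccccc2)c1 | starting material
17 | 2α,3α-epoxy-5,7-bis(benzyloxy)chroman with the same 4β dimer substituent | O=C(O[C@@H]1[C@@H](c2c(OCc3ccccc3)cc(OCc3ccccc3)c3c2O[C@H](c2ccc(OCc4ccccc4)c(OCc4ccccc4)c2)[C@H](OC(=O)c2cc(OCc4ccccc4)c(OCc4ccccc4)c(OCc4ccccc4)c2)C3)c2c(OCc3ccccc3)cc(OCc3ccccc3)c([C@H]3c4c(OCc5ccccc5)cc(OCc5ccccc5)cc4O[C@H]5[C@@H]3O5)c2O[C@@H]1c1ccc(OCc2ccccc2)c(OCc2ccccc2)c1)c1cc(OCc2ccccc2)c(OCc2ccccc2)c(OCc2ccccc2)c1 | intermediate (not isolated)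
18 | tris[3,4-bis(benzyloxy)phenyl]alane | [Al](c1ccc(OCc2ccccc2)c(OCc2ccccc2)c1)(c1ccc(OCc2ccccc2)c(OCc2ccccc2)c1)c1ccc(OCc2ccccc2)c(OCc2ccccc2)c1 | intermediate (not isolated)
19 | 5,7,3',4'-tetra-O-benzylepicatechin-(4β→8)-ECG(Bn7)-(4β→8)-ECG(Bn7), top 3-OH free | O=C(O[C@@H]1[C@@H](c2c(OCc3ccccc3)cc(OCc3ccccc3)c3c2O[C@H](c2ccc(OCc4ccccc4)c(OCc4ccccc4)c2)[C@H](OC(=O)c2cc(OCc4ccccc4)c(OCc4ccccc4)c(OCc4ccccc4)c2)C3)c2c(OCc3ccccc3)cc(OCc3ccccc3)c([C@H]3c4c(OCc5ccccc5)cc(OCc5ccccc5)cc4O[C@H](c4ccc(OCc5ccccc5)c(OCc5ccccc5)c4)[C@@H]3O)c2O[C@@H]1c1ccc(OCc2ccccc2)c(OCc2ccccc2)c1)c1cc(OCc2ccccc2)c(OCc2ccccc2)c(OCc2ccccc2)c1 | intermediate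
20 | epicatechin-(4β→8)-epicatechin 3-O-gallate-(4β→8)-epicatechin 3-O-gallate (CNP0279403.1) | O=C(O[C@@H]1[C@@H](c2c(O)cc(O)c3c2O[C@H](c2ccc(O)c(O)c2)[C@H](OC(=O)c2cc(O)c(O)c(O)c2)C3)c2c(O)cc(O)c([C@H]3c4c(O)cc(O)cc4O[C@H](c4ccc(O)c(O)c4)[C@@H]3O)c2O[C@@H]1c1ccc(O)c(O)c1)c1cc(O)c(O)c(O)c1 | target

**Step count and risks**

Total: 11 steps. Longest linear sequence: 10 steps (1, 3, 4, 5, 6, 7, 8, 9, 10, 11).

Step 10 (epoxidation and aryl transfer). The epoxide may rearrange by hydride shift to the chroman-3-one under the Lewis acid, the aryl group may arrive from the β face or add to a gallate carbonyl, or the dioxirane may oxidise the electron-rich rings. The fallback attaches the top unit as an intact flavan by the established cationic 4→8 coupling and sets out from 2 and 8. Compound 2 is oxidised with DDQ and 2-ethoxyethanol (CH2Cl2, rt) to 4β-(2-ethoxyethoxy)-5,7,3',4'-tetra-O-benzylepicatechin F1. Bromide 8 is reduced with Bu3SnH and AIBN (toluene, 90 °C) to the bromine-free dimer ECG(Bn7)-(4β→8)-ECG(Bn7) F2. Condensation of F1 with an excess of F2 under TMSOTf (CH2Cl2, −40 °C) should join C4 of the cation, from the β face, to the upper-unit C8 of F2 and comes back to the route at 19. This gives up the ring C annulation but takes all three top-unit stereocentres from the chiral pool and substrate control.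

Step 8 (key annulation). The iminium ion of a 2,6-dioxygenated β-aryl enal is hindered and poorly electrophilic, so addition may be slow, catalyst and substrate control may be mismatched, or a second alkylation may intervene. If the catalyst proves to direct the arene to the other face, its enantiomer is used instead. The fallback replaces catalysis by a tether and sets out from 11. Pinnick oxidation (NaClO2, NaH2PO4, 2-methyl-2-butene, t-BuOH/H2O) gives the dimer (E)-propenoic acid F3. Steglich esterification with 12 (DCC, DMAP) gives the 3,5-bis(benzyloxy)phenyl cinnamate F4. Intramolecular Friedel–Crafts hydroarylation (BF3·OEt2, CH2Cl2, −20 °C) closes the 4-aryl-3,4-dihydrocoumarin F5, with C4 set only by the resident stereocentres and the diastereomers separated. Reduction with i-Bu2AlH (1.1 equiv, toluene, −78 °C), which should attack the aryl lactone before the hindered alkyl gallates, comes back to the route at 13.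

Step 6 (cationic dimerisation). Ionisation of the electrophile, deactivated by the bromine and the 3-O-acyl group, may be sluggish, and attack through C6 of the nucleophile or further condensation of the product may compete. The fallback reverses the order of coupling and acylation and sets out from 6 and 2. The free-hydroxyl ether 6 is condensed with an excess of 2 (TMSOTf, CH2Cl2, −40 °C) to the 8-bromo dimer diol F6. Double Steglich esterification of F6 with 3 (DCC, DMAP, CH2Cl2) comes back to the route at 8.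

**Further compounds**

F1 | step 10 | 4β-(2-ethoxyethoxy)-5,7,3',4'-tetra-O-benzylepicatechin | O[C@@H]1[C@@H](OCCOCC)c2c(OCc3ccccc3)cc(OCc3ccccc3)cc2O[C@@H]1c1ccc(OCc2ccccc2)c(OCc2ccccc2)c1
F2 | step 10 | ECG(Bn7)-(4β→8)-ECG(Bn7), bromine-free dimer | O=C(O[C@@H]1[C@@H](c2c(OCc3ccccc3)cc(OCc3ccccc3)c3c2O[C@H](c2ccc(OCc4ccccc4)c(OCc4ccccc4)c2)[C@H](OC(=O)c2cc(OCc4ccccc4)c(OCc4ccccc4)c(OCc4ccccc4)c2)C3)c2c(OCc3ccccc3)cc(OCc3ccccc3)cc2O[C@@H]1c1ccc(OCc2ccccc2)c(OCc2ccccc2)c1)c1cc(OCc2ccccc2)c(OCc2ccccc2)c(OCc2ccccc2)c1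
F3 | step 8 | (E)-3-[upper-unit C8 of ECG(Bn7)-(4β→8)-ECG(Bn7)]propenoic acid | O=C(O[C@@H]1[C@@H](c2c(OCc3ccccc3)cc(OCc3ccccc3)c3c2O[C@H](c2ccc(OCc4ccccc4)c(OCc4ccccc4)c2)[C@H](OC(=O)c2cc(OCc4ccccc4)c(OCc4ccccc4)c(OCc4ccccc4)c2)C3)c2c(OCc3ccccc3)cc(OCc3ccccc3)c(/C=C/C(=O)O)c2O[C@@H]1c1ccc(OCc2ccccc2)c(OCc2ccccc2)c1)c1cc(OCc2ccccc2)c(OCc2ccccc2)c(OCc2ccccc2)c1
F4 | step 8 | 3,5-bis(benzyloxy)phenyl ester of acid F3 | O=C(O[C@@H]1[C@@H](c2c(OCc3ccccc3)cc(OCc3ccccc3)c3c2O[C@H](c2ccc(OCc4ccccc4)c(OCc4ccccc4)c2)[C@H](OC(=O)c2cc(OCc4ccccc4)c(OCc4ccccc4)c(OCc4ccccc4)c2)C3)c2c(OCc3ccccc3)cc(OCc3ccccc3)c(/C=C/C(=O)Oc3cc(OCc4ccccc4)cc(OCc4ccccc4)c3)c2O[C@@H]1c1ccc(OCc2ccccc2)c(OCc2ccccc2)c1)c1cc(OCc2ccccc2)c(OCc2ccccc2)c(OCc2ccccc2)c1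
F5 | step 8 | 5,7-bis(benzyloxy)-3,4-dihydrocoumarin with the dimer C8 at C4 (β) | O=C(O[C@@H]1[C@@H](c2c(OCc3ccccc3)cc(OCc3ccccc3)c3c2O[C@H](c2ccc(OCc4ccccc4)c(OCc4ccccc4)c2)[C@H](OC(=O)c2cc(OCc4ccccc4)c(OCc4ccccc4)c(OCc4ccccc4)c2)C3)c2c(OCc3ccccc3)cc(OCc3ccccc3)c([C@H]3c4c(OCc5ccccc5)cc(OCc5ccccc5)cc4OC(=O)C3)c2O[C@@H]1c1ccc(OCc2ccccc2)c(OCc2ccccc2)c1)c1cc(OCc2ccccc2)c(OCc2ccccc2)c(OCc2ccccc2)c1
F6 | step 6 | 8-bromo-5,7,3',4'-tetra-O-benzylepicatechin-(4β→8)-5,7,3',4'-tetra-O-benzylepicatechin, both 3-OH free | O[C@@H]1[C@@H](c2c(OCc3ccccc3)cc(OCc3ccccc3)c3c2O[C@H](c2ccc(OCc4ccccc4)c(OCc4ccccc4)c2)[C@H](O)C3)c2c(OCc3ccccc3)cc(OCc3ccccc3)c(Br)c2O[C@@H]1c1ccc(OCc2ccccc2)c(OCc2ccccc2)c1
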